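**Plan**

- Retrosynthesis: the catechol ketal is removed last; C7–OH goes back to C7–Br and the C5–acrylate bond to C5–Br. Ring A is then cut at C3a–C4 and C7–C7a, giving 3,5-dibromo-2-pyrone and a lactone-derived ketene acetal. The lactone is cut at C2–C3 (aldol) and at its acyl C–O bond.
- Enabling feature: O1, C2, C3, C3a and C7a are the five ring atoms of a trans γ-aryl paraconic ester lactone (C7a is the lactone carbonyl carbon, C3a its α-carbon). C4, C5, C6 and C7 with their 5,7-substituents are C6, C5, C4 and C3 of a 3,5-dibromo-2-pyrone.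
- Forward order: the oxygen ring is made first (syn aldol, lactonisation) and its carbonyl is raised to an orthoester. Ring A is then grown on it by pyrone cycloaddition with loss of CO2 and methanol. The acrylate (C5) and the hydroxyl (C7) replace the two bromines, and the catechol is unmasked.
- Stereochemistry: C2 and C3 both come from one auxiliary-controlled syn aldol with (R)-4-benzyl-oxazolidinone. Lactonisation turns syn into trans (2R,3R), and no later step forms or breaks a bond at either centre.

Key step: step 8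

Remark: the target is read as the (2R,3R)-trans isomer. The locants C2–C7a of the target dihydrobenzofuran are used for the corresponding atoms of all precursors.

**Route**

Step 1
Reactants: 1 3,4-dihydroxybenzaldehyde
Product: 2 2,2-dimethyl-1,3-benzodioxole-5-carbaldehyde
Conditions: 2,2-dimethoxypropane, p-TsOH·H2O (cat.), benzene, reflux, Soxhlet with CaCl2
Reagents that add atoms: 2,2-dimethoxypropane, COC(C)(C)OC
Why: Acid-catalysed transketalisation gives the cyclic isopropylidene ketal of the catechol, and continuous trapping of methanol drives this deactivated catechol to completion.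

Step 2
Reactants: 3 (4R)-4-benzyl-1,3-oxazolidin-2-one; 4 methyl 4-chloro-4-oxobutanoate
Product: 6 methyl 4-[(4R)-4-benzyl-2-oxo-1,3-oxazolidin-3-yl]-4-oxobutanoate, via N-lithio oxazolidinone 5 (not isolated)
Conditions: n-BuLi, THF, −78 °C; then 4, −78 → 0 °C
Reagents that add atoms: none
Why: N-acylation of the lithiated oxazolidinone (imide formation) occurs at the acid chloride, which is far more electrophilic than the methyl ester of the same reagent.

Step 3
Reactants: 6 methyl 4-[(4R)-4-benzyl-2-oxo-1,3-oxazolidin-3-yl]-4-oxobutanoate; 2 2,2-dimethyl-1,3-benzodioxole-5-carbaldehyde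
Product: 9 (4R)-4-benzyl-3-{[(2R,3R)-2-(2,2-dimethyl-1,3-benzodioxol-5-yl)-5-oxooxolan-3-yl]carbonyl}-1,3-oxazolidin-2-one, via Z dibutylboron enolate 7 (not isolated), via syn boron aldolate 8 (not isolated)
Conditions: n-Bu2BOTf, i-Pr2NEt, CH2Cl2, 0 °C; 2, −78 °C → rt; pH 7 buffer, MeOH, 30% H2O2, 0 °C
Reagents that add atoms: none
Why: In this Evans syn aldol reaction, soft enolisation takes place only at the imide α-carbon and gives the Z boron enolate, whose chair (Zimmerman–Traxler) transition state with the auxiliary benzyl group shielding one face sets both new centres as R (syn), and the aldolate oxygen then closes onto the methyl ester (5-exo-trig lactonisation), which turns the syn aldol into the trans lactone.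

Step 4
Reactants: 9 lactone imide
Product: 11 (2R,3R)-2-(2,2-dimethyl-1,3-benzodioxol-5-yl)-5-oxooxolane-3-carboxylic acid, via lithium peroxycarboxylate 10 (not isolated)
Conditions: LiOH, 30% H2O2, THF–H2O, 0 °C; Na2SO3 aq.; then 1 M HCl to pH 3, 0 °C
Reagents that add atoms: hydrogen peroxide, OO
Why: Hydroperoxide cleavage of the N-acyl oxazolidinone (LiOOH auxiliary removal) attacks the exocyclic imide carbonyl selectively and is too weakly basic to epimerise the α-centre, and any lactone opened by hydroxide closes again on acidification.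

Step 5
Reactants: 11 lactone acid
Product: 12 methyl (2R,3R)-2-(2,2-dimethyl-1,3-benzodioxol-5-yl)-5-oxooxolane-3-carboxylate
Conditions: TMSCHN2, PhMe–MeOH (4:1), 0 °C
Reagents that add atoms: trimethylsilyldiazomethane, C[Si](C)(C)C=[N+]=[N-]
Why: Esterification with the diazoalkane runs under neutral conditions, which avoids the base-induced β-elimination (ring opening) to which paraconic esters are prone.

Step 6
Reactants: 12 lactone methyl ester
Product: 14 methyl (2R,3R)-2-(2,2-dimethyl-1,3-benzodioxol-5-yl)-5,5-dimethoxyoxolane-3-carboxylate, via lactonium tetrafluoroborate 13 (not isolated)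
Conditions: Me3OBF4, CH2Cl2, rt; then NaOMe, MeOH, −78 → 0 °C; filtration through basic Al2O3
Reagents that add atoms: trimethyloxonium tetrafluoroborate, C[O+](C)C.F[B-](F)(F)F; sodium methoxide, C[O-].[Na+]
Why: Meerwein O-alkylation of the lactone carbonyl, the most basic oxygen in the molecule, gives a dialkoxycarbenium salt to which methoxide adds at carbon, the classical conversion of a lactone into its cyclic orthoester.

Step 7
Reactants: 15 coumalic acid
Product: 17 3,5-dibromo-2H-pyran-2-one, via 5-bromo-2H-pyran-2-one 16 (not isolated)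
Conditions: NBS (2.5 equiv), LiOAc (cat.), MeCN–H2O, rt
Reagents that add atoms: N-bromosuccinimide, O=C1CCC(=O)N1Br
Why: Hunsdiecker-type bromodecarboxylation at the carboxyl-bearing C5, an enol ether β-carbon, is followed by electrophilic bromination of the second nucleophilic ring position, C3.

Step 8
Reactants: 14 orthoester; 17 3,5-dibromo-2H-pyran-2-one
Product: 21 methyl (2R,3R)-5,7-dibromo-2-(2,2-dimethyl-1,3-benzodioxol-5-yl)-2,3-dihydro-1-benzofuran-3-carboxylate, via ketene acetal 18 (not isolated), via bridged lactone cycloadduct 19 (not isolated), via cyclohexadienyl ketal 20 (not isolated)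
Conditions: TMSOTf, i-Pr2NEt, CH2Cl2, −20 → 0 °C; then 17 (1.3 equiv), PhMe, rt → 110 °C
Reagents that add atoms: none
Why: TMSOTf abstracts one methoxy group of 14 as TMSOMe and the amine removes a C3a proton from the short-lived dialkoxycarbenium ion (the acetal-to-enol-ether elimination applied to an orthoester), so ketene acetal 18 is released cold and without free acid. Its nucleophilic carbon (the later C3a) bonds to the electrophilic C6 of the electron-poor pyrone and its acetal carbon (the later C7a) to the bromine-bearing C3 in an inverse-electron-demand Diels–Alder reaction that gives bridged lactone 19; on heating, 19 expels CO2 in a retro-[4+2] reaction and cyclohexadienyl ketal 20 loses methanol and the C3a hydrogen to become aromatic. The closest known reaction type is the benzannulation of 2-pyrones with ketene acetals, including those released in situ from orthoesters, which ends in alkoxyarenes after loss of CO2 and alcohol. Ring A is closed by this intermolecular [4+2] annulation onto the five-membered ring, the new bonds being C3a–C4 and C7–C7a; the four centres created in 19 are transient, no new centre remains in 21, and C2 and C3 are spectators, a possible epimerisation at C3 being corrected towards trans by C2. The step needs regioselectivity in the cycloaddition, which the match of the donor carbon with pyrone C6 secures and which places the bromines on C5 and C7; it also needs loss of the exocyclic methoxy group rather than opening at O1, which the cis ring fusion favours because it holds that methoxy group syn to the C3a hydrogen while a cleaved ring oxygen stays tethered and can only close again.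

Step 9
Reactants: 21 dibromo dihydrobenzofuran ester; 22 methyl acrylate
Product: 23 methyl (2R,3R)-7-bromo-2-(2,2-dimethyl-1,3-benzodioxol-5-yl)-5-[(E)-3-methoxy-3-oxoprop-1-en-1-yl]-2,3-dihydro-1-benzofuran-3-carboxylate
Conditions: 22 (1.05 equiv), Pd2(dba)3 (cat.), P(t-Bu)3, Cy2NMe, dioxane, rt
Reagents that add atoms: none
Why: In this Mizoroki–Heck reaction, zerovalent palladium carrying the bulky phosphine should insert into the C5–Br bond, which has two ortho hydrogens, in preference to the C7–Br bond flanked by O1, and syn insertion followed by β-hydride elimination gives the E acrylate.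

Step 10
Reactants: 23 bromo acrylate
Product: 24 methyl (2R,3R)-2-(2,2-dimethyl-1,3-benzodioxol-5-yl)-5-[(E)-3-methoxy-3-oxoprop-1-en-1-yl]-7-(4,4,5,5-tetramethyl-1,3,2-dioxaborolan-2-yl)-2,3-dihydro-1-benzofuran-3-carboxylate
Conditions: B2pin2, Pd(dppf)Cl2 (cat.), KOAc, dioxane, 85 °C
Reagents that add atoms: bis(pinacolato)diboron, CC1(C)OB(OC1(C)C)B1OC(C)(C)C(C)(C)O1
Why: Miyaura borylation converts the one remaining aryl bromide under weakly basic acetate conditions that leave both esters and the C3 hydrogen alone.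

Step 11
Reactants: 24 arylboronate
Product: 25 methyl (2R,3R)-2-(2,2-dimethyl-1,3-benzodioxol-5-yl)-7-hydroxy-5-[(E)-3-methoxy-3-oxoprop-1-en-1-yl]-2,3-dihydro-1-benzofuran-3-carboxylate
Conditions: 30% H2O2, NaHCO3, THF–H2O, 0 °C → rt
Reagents that add atoms: hydrogen peroxide, OO
Why: Hydroperoxide oxidation of the arylboronate (1,2-shift of the aryl group from boron to oxygen) gives the C7 phenol, and at this pH the electron-poor acrylate should not be epoxidised.

Step 12
Reactants: 25 phenol acetonide
Product: 26 methyl (2R,3R)-2-(3,4-dihydroxyphenyl)-7-hydroxy-5-[(E)-3-methoxy-3-oxoprop-1-en-1-yl]-2,3-dihydro-1-benzofuran-3-carboxylate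
Conditions: TFA–H2O (9:1), 0 °C → rt
Reagents that add atoms: none
Why: Acid hydrolysis of the catechol isopropylidene ketal leaves methyl esters and the acrylate intact, and a reversible opening at the benzylic C2–O1 bond could only return the trans isomer fixed by C3.

**Compound list**

1 | 3,4-dihydroxybenzaldehyde | O=Cc1ccc(O)c(O)c1 | starting material
2 | 2,2-dimethyl-1,3-benzodioxole-5-carbaldehyde | O=Cc1ccc2OC(C)(C)Oc2c1 | intermediate
3 | (4R)-4-benzyl-1,3-oxazolidin-2-one | O=C1N[C@H](Cc2ccccc2)CO1 | starting material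
4 | methyl 4-chloro-4-oxobutanoate | COC(=O)CCC(=O)Cl | starting material
5 | N-lithio (4R)-4-benzyl-1,3-oxazolidin-2-one (not isolated) | O=C1N([Li])[C@H](Cc2ccccc2)CO1 | intermediate
6 | methyl 4-[(4R)-4-benzyl-2-oxo-1,3-oxazolidin-3-yl]-4-oxobutanoate | COC(=O)CCC(=O)N1[C@H](Cc2ccccc2)COC1=O | intermediate
7 | methyl (3Z)-4-[(4R)-4-benzyl-2-oxo-1,3-oxazolidin-3-yl]-4-[(dibutylboranyl)oxy]but-3-enoate (not isolated) | COC(=O)C/C=C(\OB(CCCC)CCCC)N1[C@H](Cc2ccccc2)COC1=O | intermediate
8 | methyl (3R)-4-[(4R)-4-benzyl-2-oxo-1,3-oxazolidin-3-yl]-3-[(R)-[(dibutylboranyl)oxy](2,2-dimethyl-1,3-benzodioxol-5-yl)methyl]-4-oxobutanoate (not isolated) | COC(=O)C[C@@H](C(=O)N1[C@H](Cc2ccccc2)COC1=O)[C@@H](OB(CCCC)CCCC)c1ccc2OC(C)(C)Oc2c1 | intermediate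
9 | (4R)-4-benzyl-3-{[(2R,3R)-2-(2,2-dimethyl-1,3-benzodioxol-5-yl)-5-oxooxolan-3-yl]carbonyl}-1,3-oxazolidin-2-one | O=C1C[C@@H](C(=O)N2[C@H](Cc3ccccc3)COC2=O)[C@H](c2ccc3OC(C)(C)Oc3c2)O1 | intermediate
10 | lithium (2R,3R)-2-(2,2-dimethyl-1,3-benzodioxol-5-yl)-5-oxooxolane-3-carboperoxoate (not isolated) | O=C1C[C@@H](C(=O)O[O-])[C@H](c2ccc3OC(C)(C)Oc3c2)O1.[Li+] | intermediate
11 | (2R,3R)-2-(2,2-dimethyl-1,3-benzodioxol-5-yl)-5-oxooxolane-3-carboxylic acid | O=C1C[C@@H](C(=O)O)[C@H](c2ccc3OC(C)(C)Oc3c2)O1 | intermediate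
12 | methyl (2R,3R)-2-(2,2-dimethyl-1,3-benzodioxol-5-yl)-5-oxooxolane-3-carboxylate | O=C1C[C@@H](C(=O)OC)[C@H](c2ccc3OC(C)(C)Oc3c2)O1 | intermediate
13 | (2R,3R)-2-(2,2-dimethyl-1,3-benzodioxol-5-yl)-5-methoxy-3-(methoxycarbonyl)-3,4-dihydro-2H-furan-1-ium tetrafluoroborate (not isolated) | COC1=[O+][C@@H](c2ccc3OC(C)(C)Oc3c2)[C@H](C(=O)OC)C1.F[B-](F)(F)F | intermediate
14 | methyl (2R,3R)-2-(2,2-dimethyl-1,3-benzodioxol-5-yl)-5,5-dimethoxyoxolane-3-carboxylate | COC1(OC)C[C@@H](C(=O)OC)[C@H](c2ccc3OC(C)(C)Oc3c2)O1 | intermediate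
15 | coumalic acid (2-oxo-2H-pyran-5-carboxylic acid) | O=C(O)C1=COC(=O)C=C1 | starting material
16 | 5-bromo-2H-pyran-2-one (not isolated) | O=C1OC=C(Br)C=C1 | intermediate
17 | 3,5-dibromo-2H-pyran-2-one | O=C1OC=C(Br)C=C1Br | intermediate
18 | methyl (2R,3R)-2-(2,2-dimethyl-1,3-benzodioxol-5-yl)-5-methoxy-2,3-dihydrofuran-3-carboxylate (ketene acetal, not isolated) | COC1=C[C@@H](C(=O)OC)[C@H](c2ccc3OC(C)(C)Oc3c2)O1 | intermediate
19 | bridged lactone from [4+2] addition of 18 across C3 and C6 of 17: a 2-oxabicyclo[2.2.2]octenone fused to the tetrahydrofuran, Br on the bridgehead next to the ketal carbon and on the alkene; the four new centres are left undefined (not isolated) | O=C1OC2C(Br)=CC1(Br)C1(OC)O[C@@H](c3ccc4OC(C)(C)Oc4c3)[C@H](C(=O)OC)C12 | intermediate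
20 | methyl (2R,3R)-5,7-dibromo-2-(2,2-dimethyl-1,3-benzodioxol-5-yl)-7a-methoxy-2,3,3a,7a-tetrahydro-1-benzofuran-3-carboxylate, cis ring fusion, C3a and C7a otherwise undefined (not isolated) | COC12O[C@@H](c3ccc4OC(C)(C)Oc4c3)[C@H](C(=O)OC)C1C=C(Br)C=C2Br | intermediate
21 | methyl (2R,3R)-5,7-dibromo-2-(2,2-dimethyl-1,3-benzodioxol-5-yl)-2,3-dihydro-1-benzofuran-3-carboxylate | Brc1cc(Br)c2c(c1)[C@@H](C(=O)OC)[C@H](c1ccc3OC(C)(C)Oc3c1)O2 | intermediate
22 | methyl acrylate | C=CC(=O)OC | starting material
23 | methyl (2R,3R)-7-bromo-2-(2,2-dimethyl-1,3-benzodioxol-5-yl)-5-[(E)-3-methoxy-3-oxoprop-1-en-1-yl]-2,3-dihydro-1-benzofuran-3-carboxylate | COC(=O)/C=C/c1cc(Br)c2c(c1)[C@@H](C(=O)OC)[C@H](c1ccc3OC(C)(C)Oc3c1)O2 | intermediate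
24 | methyl (2R,3R)-2-(2,2-dimethyl-1,3-benzodioxol-5-yl)-5-[(E)-3-methoxy-3-oxoprop-1-en-1-yl]-7-(4,4,5,5-tetramethyl-1,3,2-dioxaborolan-2-yl)-2,3-dihydro-1-benzofuran-3-carboxylate | COC(=O)/C=C/c1cc(B4OC(C)(C)C(C)(C)O4)c2c(c1)[C@@H](C(=O)OC)[C@H](c1ccc3OC(C)(C)Oc3c1)O2 | intermediate
25 | methyl (2R,3R)-2-(2,2-dimethyl-1,3-benzodioxol-5-yl)-7-hydroxy-5-[(E)-3-methoxy-3-oxoprop-1-en-1-yl]-2,3-dihydro-1-benzofuran-3-carboxylate | COC(=O)/C=C/c1cc(O)c2c(c1)[C@@H](C(=O)OC)[C@H](c1ccc3OC(C)(C)Oc3c1)O2 | intermediate
26 | methyl (2R,3R)-2-(3,4-dihydroxyphenyl)-7-hydroxy-5-[(E)-3-methoxy-3-oxoprop-1-en-1-yl]-2,3-dihydro-1-benzofuran-3-carboxylate | COC(=O)/C=C/c1cc(O)c2c(c1)[C@@H](C(=O)OC)[C@H](c1ccc(O)c(O)c1)O2 | target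

**Step count**

Total steps: 12. Longest linear sequence: 10 steps (steps 1, 3, 4, 5, 6, 8, 9, 10, 11, 12; the branch through step 2 is equally long).

**Steps most likely to fail**

1. Step 8. The ketene acetal may be reprotonated and lost through heterolysis of the benzylic C2–O1 bond before it meets the pyrone, or aromatisation may take the course of ring opening at O1 instead of loss of methanol. The fallback sets out from lactone ester 12 and comes back at 21. Thionation of the lactone carbonyl with Lawesson's reagent in toluene should give the thionolactone F1. Chemoselective S-methylation with MeOTf gives the S-methyl thionium triflate F2, which i-Pr2NEt deprotonates to the isolable ketene O,S-acetal F3. F3 is heated with 17 in toluene under acid-free conditions and adds with the same orientation to give the bridged cycloadduct F4. Loss of CO2 leads to the cyclohexadienyl O,S-ketal F5, in which the much better thiolate leaving group enforces exocyclic loss, here of methanethiol, and so delivers 21.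

2. Step 9. Site discrimination between the C5 and C7 bromides in the oxidative addition may be insufficient, and over-reaction to the bis-acrylate may set in. The fallback sets out from pyrone 17 (with orthoester 14 as partner) and comes back at 23; it moves the site selection to the pyrone. A copper-promoted Stille coupling of 17 with methyl (E)-3-(tributylstannyl)acrylate [Pd(PPh3)4, CuI (1 equiv), DMF, 50 °C] is used, conditions under which this pyrone is known to couple at C5 rather than C3. It should give the pyrone acrylate F6, whose conjugated ester further activates C6. Cycloaddition with ketene acetal 18, released from 14 as in step 8, gives the bridged cycloadduct F7, and loss of CO2 gives the cyclohexadienyl ketal F8. Loss of methanol from F8 delivers 23 directly, so that no selection between two aryl bromides is needed.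

3. Step 6. Methylation may spread over the ester and ether oxygens, or the benzylic C–O bond of the lactonium ion may ionise before methoxide is added, with loss of the ring. The fallback sets out from lactone ester 12 and comes back at 21; it avoids alkylation altogether. Soft enolisation of the lactone with TBSOTf and Et3N (CH2Cl2, −78 → 0 °C) occurs at the more basic lactone carbonyl and its unhindered α-methylene and should give the silyl ketene acetal F9. F9 is heated with 17 in toluene in place of 18 and gives the bridged cycloadduct F10. Loss of CO2 gives the cyclohexadienyl silyl ketal F11, which aromatises by loss of tert-butyldimethylsilanol to 21.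

**Further compounds**

F1 | step 8 | methyl (2R,3R)-2-(2,2-dimethyl-1,3-benzodioxol-5-yl)-5-sulfanylideneoxolane-3-carboxylate | S=C1C[C@@H](C(=O)OC)[C@H](c2ccc3OC(C)(C)Oc3c2)O1
F2 | step 8 | (2R,3R)-2-(2,2-dimethyl-1,3-benzodioxol-5-yl)-3-(methoxycarbonyl)-5-(methylsulfanyl)-3,4-dihydro-2H-furan-1-ium trifluoromethanesulfonate | CSC1=[O+][C@@H](c2ccc3OC(C)(C)Oc3c2)[C@H](C(=O)OC)C1.[O-]S(=O)(=O)C(F)(F)F
F3 | step 8 | methyl (2R,3R)-2-(2,2-dimethyl-1,3-benzodioxol-5-yl)-5-(methylsulfanyl)-2,3-dihydrofuran-3-carboxylate | CSC1=C[C@@H](C(=O)OC)[C@H](c2ccc3OC(C)(C)Oc3c2)O1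
F4 | step 8 | bridged lactone from [4+2] addition of F3 across C3 and C6 of 17 (methylsulfanyl analogue of 19, new centres undefined) | O=C1OC2C(Br)=CC1(Br)C1(SC)O[C@@H](c3ccc4OC(C)(C)Oc4c3)[C@H](C(=O)OC)C12
F5 | step 8 | methyl (2R,3R)-5,7-dibromo-2-(2,2-dimethyl-1,3-benzodioxol-5-yl)-7a-(methylsulfanyl)-2,3,3a,7a-tetrahydro-1-benzofuran-3-carboxylate | CSC12O[C@@H](c3ccc4OC(C)(C)Oc4c3)[C@H](C(=O)OC)C1C=C(Br)C=C2Br
F6 | step 9 | methyl (E)-3-(3-bromo-2-oxo-2H-pyran-5-yl)prop-2-enoate | COC(=O)/C=C/C1=COC(=O)C(Br)=C1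
F7 | step 9 | bridged lactone from [4+2] addition of 18 across C3 and C6 of F6 (new centres undefined) | O=C1OC2C(/C=C/C(=O)OC)=CC1(Br)C1(OC)O[C@@H](c3ccc4OC(C)(C)Oc4c3)[C@H](C(=O)OC)C12
F8 | step 9 | methyl (2R,3R)-7-bromo-2-(2,2-dimethyl-1,3-benzodioxol-5-yl)-7a-methoxy-5-[(E)-3-methoxy-3-oxoprop-1-en-1-yl]-2,3,3a,7a-tetrahydro-1-benzofuran-3-carboxylate | COC12O[C@@H](c3ccc4OC(C)(C)Oc4c3)[C@H](C(=O)OC)C1C=C(/C=C/C(=O)OC)C=C2Br
F9 | step 6 | methyl (2R,3R)-5-{[tert-butyl(dimethyl)silyl]oxy}-2-(2,2-dimethyl-1,3-benzodioxol-5-yl)-2,3-dihydrofuran-3-carboxylate | CC(C)(C)[Si](C)(C)OC1=C[C@@H](C(=O)OC)[C@H](c2ccc3OC(C)(C)Oc3c2)O1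
F10 | step 6 | bridged lactone from [4+2] addition of F9 across C3 and C6 of 17 (silyloxy analogue of 19, new centres undefined) | O=C1OC2C(Br)=CC1(Br)C1(O[Si](C)(C)C(C)(C)C)O[C@@H](c3ccc4OC(C)(C)Oc4c3)[C@H](C(=O)OC)C12
F11 | step 6 | methyl (2R,3R)-5,7-dibromo-7a-{[tert-butyl(dimethyl)silyl]oxy}-2-(2,2-dimethyl-1,3-benzodioxol-5-yl)-2,3,3a,7a-tetrahydro-1-benzofuran-3-carboxylate | CC(C)(C)[Si](C)(C)OC12O[C@@H](c3ccc4OC(C)(C)Oc4c3)[C@H](C(=O)OC)C1C=C(Br)C=C2Br
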